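**Strategy.** The 11-oxabicyclo[4.4.1]undecane core is unzipped at the C5–O ether bond and the C7–C8 bond (locants in the remark below), back to an open chain carrying a free tertiary C10 hydroxyl, a trans C5–C6 epoxide joined to a (Z)-2-(bromomethyl)enoate, and a C8 aldehyde. In one flask, acid first drives 7-exo opening of the epoxide by the C10 hydroxyl (first oxepane, inversion at C5), then indium-mediated Barbier allylation of C8 by C7 closes the second oxepane and unveils the C11 exo-methylene. The step exploits the 1,3-relation of C5 and C7 across the oxygenated C6 in ring A (O, C5–C10), whose bridgeheads C5 and C10 are trans-bridged.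

Key step: step 12

Remark: germacrane-type locants are used (C10 = quaternary ether carbon with the C14 methyl, C5 = ether CH, C6 = lactone CH–O, C7 bears C11(=C13H2)–C12(=O), C8 = angelate carbinol, C9 = CH2, C3 = acetoxy CH, C4 bears C15H2OAc). The 5R,10R descriptors place C4 and C1 on opposite faces of ring A, i.e. an inside,outside (trans-bridged) bicycle, and the route is built to deliver exactly that relation.

Step 1
Reactants: 1 (R)-linalool
Product: 3 (3R)-3,7-dimethyloct-6-ene-1,3-diol, via B-alkyl-9-BBN adduct 2 (not isolated)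
Conditions: 9-BBN (2.2 equiv), THF, 0 °C → rt; then 3 M NaOH, 30% H2O2, 0 °C
Reagents that add atoms: hydrogen peroxide, OO
Why: Hydroboration–oxidation; 9-BBN adds only to the monosubstituted vinyl group with boron on the terminal carbon, the trisubstituted alkene and the linalool stereocentre (future C10) are untouched.

Step 2
Reactants: 3 (3R)-3,7-dimethyloct-6-ene-1,3-diol
Product: 4 (4R)-2,2,4-trimethyl-4-(4-methylpent-3-en-1-yl)-1,3-dioxane
Conditions: 2,2-dimethoxypropane, PPTS (cat.), CH2Cl2, rt
Reagents that add atoms: 2,2-dimethoxypropane, COC(C)(C)OC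
Why: Acetonide formation (transketalisation) closes a six-membered dioxane over the primary and tertiary hydroxyls, so that no lactol can form and be oxidised in the iridium step.

Step 3
Reactants: 4 (4R)-2,2,4-trimethyl-4-(4-methylpent-3-en-1-yl)-1,3-dioxane
Product: 6 3-[(4R)-2,2,4-trimethyl-1,3-dioxan-4-yl]propan-1-ol, via dioxanyl propanal 5 (not isolated)
Conditions: O3, CH2Cl2/MeOH, −78 °C; then NaBH4, −78 °C → rt
Reagents that add atoms: ozone, [O-][O+]=O
Why: Ozonolysis of the only C=C bond followed by borohydride reduction in the same flask gives the C3 primary alcohol; the acetonide is inert and no stereocentre is involved.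

Step 4
Reactants: 6 3-[(4R)-2,2,4-trimethyl-1,3-dioxan-4-yl]propan-1-ol; 7 4-vinyl-1,3-dioxolan-2-one
Product: 8 (2S,3S)-5-[(4R)-2,2,4-trimethyl-1,3-dioxan-4-yl]-2-vinylpentane-1,3-diol
Conditions: [Ir(cod)Cl]2 (2.5 mol%), (R)-SEGPHOS (5 mol%), 4-cyano-3-nitrobenzoic acid (10 mol%), K3PO4 (cat.), THF, 70 °C
Reagents that add atoms: none
Why: Krische allylation (iridium-catalysed transfer-hydrogenative carbonyl (hydroxymethyl)allylation): the alcohol is dehydrogenated to the aldehyde and attacked by the (E)-σ-allyliridium through a closed chair, so C3/C4 come out anti from the allyl geometry and in the 3S,4S sense from the ligand (the ligand antipode is the one that gives this sense; the other would be used if a model shows the reverse).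

Step 5
Reactants: 8 (2S,3S)-5-[(4R)-2,2,4-trimethyl-1,3-dioxan-4-yl]-2-vinylpentane-1,3-diol
Product: 9 (4R)-4-{2-[(4S,5S)-2,2-di-tert-butyl-5-vinyl-1,3,2-dioxasilinan-4-yl]ethyl}-2,2,4-trimethyl-1,3-dioxane
Conditions: tBu2Si(OTf)2, 2,6-lutidine, CH2Cl2, 0 °C
Reagents that add atoms: di-tert-butylsilyl bis(trifluoromethanesulfonate), CC(C)(C)[Si](OS(=O)(=O)C(F)(F)F)(OS(=O)(=O)C(F)(F)F)C(C)(C)C
Why: Silylene protection of the 1,3-diol; the group is acid-stable, orthogonal to the acetonide and, unlike acetates, cannot act as a neighbouring group toward the later epoxide.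

Step 6
Reactants: 9 silylene acetonide; 10 (E)-crotonaldehyde
Product: 11 (E)-3-{(4S,5S)-2,2-di-tert-butyl-4-[2-((4R)-2,2,4-trimethyl-1,3-dioxan-4-yl)ethyl]-1,3,2-dioxasilinan-5-yl}prop-2-enal
Conditions: second-generation Hoveyda–Grubbs catalyst (5 mol%), crotonaldehyde (5 equiv), CH2Cl2, 40 °C
Reagents that add atoms: none
Why: Olefin cross-metathesis of the terminal vinyl group with excess crotonaldehyde should give the (E)-enal under thermodynamic control; the allylic centre C4 is not touched.

Step 7
Reactants: 11 (E)-enal acetonide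
Product: 12 (E)-3-{(4S,5S)-2,2-di-tert-butyl-4-[(3R)-3,5-dihydroxy-3-methylpentyl]-1,3,2-dioxasilinan-5-yl}prop-2-enal
Conditions: AcOH/THF/H2O (3:1:1), rt
Reagents that add atoms: none
Why: Acetal hydrolysis removes the acetonide while the silylene and the enal survive, so the C8 and C10 hydroxyls are freed before any epoxide is present.

Step 8
Reactants: 12 dihydroxy (E)-enal
Product: 13 (2R,3S)-3-{(4S,5R)-2,2-di-tert-butyl-4-[(3R)-3,5-dihydroxy-3-methylpentyl]-1,3,2-dioxasilinan-5-yl}oxirane-2-carbaldehyde
Conditions: 35% aq H2O2, (R)-2-{bis[3,5-bis(trifluoromethyl)phenyl](trimethylsilyloxy)methyl}pyrrolidine (10 mol%), CH2Cl2, rt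
Reagents that add atoms: hydrogen peroxide, OO
Why: Iminium-catalysed asymmetric epoxidation of the enal; the diarylprolinol silyl ether shields one face, so the trans (2R,3S)-epoxy aldehyde (5S,6R in target locants) should form under catalyst control irrespective of C4.

Step 9
Reactants: 13 epoxy aldehyde; 14 methyl acrylate
Product: 15 methyl 2-{hydroxy[(2S,3S)-3-(silinanyl)oxiran-2-yl]methyl}acrylate (silinanyl as in 13; both C7 epimers)
Conditions: methyl acrylate (excess), DABCO (1 equiv), 1,4-dioxane/H2O (1:1), rt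
Reagents that add atoms: none
Why: Morita–Baylis–Hillman reaction on the activated α-oxygenated aldehyde; the new carbinol centre C7 forms as a mixture, which does not matter because it becomes sp2 in step 11.

Step 10
Reactants: 15 Morita–Baylis–Hillman adduct
Product: 16 the corresponding C8 aldehyde (3-hydroxy-3-methyl-5-oxopentyl side chain)
Conditions: TEMPO (10 mol%), PhI(OAc)2, NaHCO3, CH2Cl2, 0 °C → rt
Reagents that add atoms: none
Why: Oxoammonium (TEMPO) oxidation is selective for the primary hydroxyl over the secondary allylic and tertiary ones and stops at the aldehyde; the buffered medium spares the epoxide.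

Step 11
Reactants: 16 hydroxy aldehyde
Product: 17 methyl (Z)-2-(bromomethyl)-3-[(2S,3S)-3-{(4S,5R)-2,2-di-tert-butyl-4-[(3R)-3-hydroxy-3-methyl-5-oxopentyl]-1,3,2-dioxasilinan-5-yl}oxiran-2-yl]prop-2-enoate
Conditions: NBS, Me2S, CH2Cl2, −40 → 0 °C
Reagents that add atoms: N-bromosuccinimide, O=C1CCC(=O)N1Br
Why: Corey–Kim-type activation of the secondary allylic hydroxyl and SN2′ entry of bromide should give the thermodynamically preferred (Z)-2-(bromomethyl)enoate, in which the ester is trans to C6 and therefore cannot attack the epoxide.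

Step 12
Reactants: 17 epoxy (Z)-bromomethyl enoate aldehyde
Product: 19 methyl 2-[(5R,6S,7R,8R,10R)-6,8-dihydroxy-10-methyl-3,15-O-(di-tert-butylsilylene)-5,10-epoxycyclodecan-7-yl]acrylate (target locants; spatial arrangement as in the target at every centre), via hydroxy oxepane bromide 18 (not isolated)
Conditions: CSA (0.2 equiv), CH2Cl2, 0 °C; then NaHCO3, solvent exchange to THF/H2O (4:1), 2 mM, In powder, rt
Reagents that add atoms: none
Why: CSA protonates the trans-epoxide and the free C10 hydroxyl attacks C5 from the rear (acid-catalysed hydroxy-epoxide cyclisation, SN2 with inversion), which forms O–C5 and frees the C6 hydroxyl; after neutralisation indium inserts into the allylic C–Br bond and the allylindium adds through its γ-carbon C7 to the C8 aldehyde, which forms C7–C8 and shifts the double bond into the C11=C13 exo-methylene. Both events are known reaction types, the Brønsted-acid hydroxy-epoxide etherification and the intramolecular Barbier allylation of 2-(bromomethyl)enoates, here run back to back in one flask. Ring B (O, C5, C4, C3, C2, C1, C10) closes 7-exo-tet by C–O bond formation and ring A (O, C5, C6, C7, C8, C9, C10) closes by C–C bond formation through a six-membered chair-like In–O transition state. C5 is set stereospecifically by inversion of the (5S,6S)-epoxide, which together with the linalool-derived C10 enforces the trans-bridged relation that an equilibrating or cationic etherification would not deliver; C7 should be set by attack anti to the C6–O bond on the face carrying the tethered aldehyde (A(1,3)-minimised conformer) and C8 by the (Z)-allylmetal chair, which gives the syn C7/C8 relation of the target. The step needs attack at C5 and not C6, secured by ring size (seven against eight) and by the electron-poor enoate that deactivates C6, and it needs the allylmetal never to sit next to an epoxide, secured by running the acid stage to completion first. The strain of the trans-bridged bicycle makes the second closure the slow event, hence high dilution and a water-tolerant allylindium.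

Step 13
Reactants: 19 bicyclic diol ester; 20 angelic acid
Product: 22 the C8 angelate of 19, via mixed angelic trichlorobenzoic anhydride 21 (not isolated)
Conditions: 2,4,6-trichlorobenzoyl chloride, Et3N, toluene, rt; then 19, DMAP (cat.), 0 °C → rt
Reagents that add atoms: none
Why: Yamaguchi esterification; the C8 hydroxyl (flanked by a CH2) should be acylated in preference to the C6 hydroxyl (flanked by two branched carbons and hydrogen-bonded to the ether oxygen), with retention at C8 and, with DMAP kept catalytic and cold, without (Z)→(E) isomerisation.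

Step 14
Reactants: 22 C8 angelate
Product: 23 3,15-O-(di-tert-butylsilylene) 6,12-lactone
Conditions: CSA (0.2 equiv), CH2Cl2, rt
Reagents that add atoms: none
Why: Acid-catalysed lactonisation (intramolecular transesterification) of the only free hydroxyl, C6–OH, onto the methyl ester closes the trans-fused α-methylene-γ-butyrolactone without touching a stereocentre.

Step 15
Reactants: 23 silylene lactone
Product: 25 CNP0346171.1, via diol lactone 24 (not isolated)
Conditions: HF·pyridine, THF/pyridine, 0 °C → rt; then Ac2O, DMAP (cat.), pyridine, rt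
Reagents that add atoms: acetic anhydride, CC(=O)OC(C)=O
Why: Fluoride cleaves the silylene (Si–O cleavage) and the crude 3,15-diol is acetylated (nucleophilic acyl substitution); lactone, angelate and all stereocentres are untouched.

**Compound list**

1 | (R)-linalool, (3R)-3,7-dimethylocta-1,6-dien-3-ol | C=C[C@](C)(O)CCC=C(C)C | starting material
2 | B-alkyl-9-BBN adduct of 1 (boron on the former terminal vinyl carbon) | C(C[C@](C)(O)CCC=C(C)C)B1C2CCCC1CCC2 | intermediate
3 | (3R)-3,7-dimethyloct-6-ene-1,3-diol | OCC[C@](C)(O)CCC=C(C)C | intermediate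
4 | (4R)-2,2,4-trimethyl-4-(4-methylpent-3-en-1-yl)-1,3-dioxane | CC1(C)OCC[C@@](C)(CCC=C(C)C)O1 | intermediate
5 | 3-[(4R)-2,2,4-trimethyl-1,3-dioxan-4-yl]propanal | CC1(C)OCC[C@@](C)(CCC=O)O1 | intermediate
6 | 3-[(4R)-2,2,4-trimethyl-1,3-dioxan-4-yl]propan-1-ol | CC1(C)OCC[C@@](C)(CCCO)O1 | intermediate
7 | 4-vinyl-1,3-dioxolan-2-one (vinyl ethylene carbonate, racemic) | C=CC1COC(=O)O1 | starting material
8 | (2S,3S)-5-[(4R)-2,2,4-trimethyl-1,3-dioxan-4-yl]-2-vinylpentane-1,3-diol | CC1(C)OCC[C@@](C)(CC[C@H](O)[C@H](CO)C=C)O1 | intermediate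
9 | (4R)-4-{2-[(4S,5S)-2,2-di-tert-butyl-5-vinyl-1,3,2-dioxasilinan-4-yl]ethyl}-2,2,4-trimethyl-1,3-dioxane | CC1(C)OCC[C@@](C)(CC[C@@H]2O[Si](C(C)(C)C)(C(C)(C)C)OC[C@@H]2C=C)O1 | intermediate
10 | (E)-crotonaldehyde | C/C=C/C=O | starting material
11 | (E)-enal from 9 (acetonide and silylene retained) | CC1(C)OCC[C@@](C)(CC[C@@H]2O[Si](C(C)(C)C)(C(C)(C)C)OC[C@@H]2/C=C/C=O)O1 | intermediate
12 | dihydroxy (E)-enal (C8–OH, C10–OH free; 3,15-O-silylene) | OCC[C@](C)(O)CC[C@@H]1O[Si](C(C)(C)C)(C(C)(C)C)OC[C@@H]1/C=C/C=O | intermediate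
13 | trans-(2R,3S)-epoxy aldehyde (5S,6R in target locants) | OCC[C@](C)(O)CC[C@@H]1O[Si](C(C)(C)C)(C(C)(C)C)OC[C@@H]1[C@@H]2O[C@H]2C=O | intermediate
14 | methyl acrylate | C=CC(=O)OC | starting material
15 | Morita–Baylis–Hillman adduct (C7 epimers) | OCC[C@](C)(O)CC[C@@H]1O[Si](C(C)(C)C)(C(C)(C)C)OC[C@@H]1[C@@H]2O[C@H]2C(O)C(=C)C(=O)OC | intermediate
16 | C8 aldehyde of 15 (C7 epimers) | O=CC[C@](C)(O)CC[C@@H]1O[Si](C(C)(C)C)(C(C)(C)C)OC[C@@H]1[C@@H]2O[C@H]2C(O)C(=C)C(=O)OC | intermediate
17 | (5S,6S)-epoxy (Z)-2-(bromomethyl)enoate C8 aldehyde with free C10–OH | O=CC[C@](C)(O)CC[C@@H]1O[Si](C(C)(C)C)(C(C)(C)C)OC[C@@H]1[C@@H]2O[C@H]2/C=C(\CBr)C(=O)OC | intermediate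
18 | hydroxy oxepane (O10–C5 closed, 5R; C6–OH free; bromide and aldehyde intact) | O=CC[C@@]1(C)CC[C@@H]2O[Si](C(C)(C)C)(C(C)(C)C)OC[C@@H]2[C@@H](O1)[C@@H](O)/C=C(\CBr)C(=O)OC | intermediate
19 | trans-bridged 11-oxabicyclo[4.4.1]undecane diol ester (C6–OH, C8–OH, C7 acrylate, 3,15-O-silylene) | C=C(C(=O)OC)[C@H]1[C@H](O)[C@@H]2O[C@](C)(CC[C@@H]3O[Si](C(C)(C)C)(C(C)(C)C)OC[C@@H]32)C[C@H]1O | intermediate
20 | angelic acid, (Z)-2-methylbut-2-enoic acid | C/C=C(/C)C(=O)O | starting material
21 | angelic 2,4,6-trichlorobenzoic anhydride | C/C=C(/C)C(=O)OC(=O)c1c(Cl)cc(Cl)cc1Cl | intermediate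
22 | C8 angelate of 19 | C=C(C(=O)OC)[C@H]1[C@H](O)[C@@H]2O[C@](C)(CC[C@@H]3O[Si](C(C)(C)C)(C(C)(C)C)OC[C@@H]32)C[C@H]1OC(=O)/C(C)=C\C | intermediate
23 | 3,15-O-silylene 8-angeloyloxy 6,12-lactone | C=C1C(=O)O[C@@H]2[C@@H]3O[C@](C)(CC[C@@H]4O[Si](C(C)(C)C)(C(C)(C)C)OC[C@@H]43)C[C@@H](OC(=O)/C(C)=C\C)[C@@H]12 | intermediate
24 | 3,15-diol 8-angeloyloxy 6,12-lactone | C=C1C(=O)O[C@@H]2[C@@H]3O[C@](C)(CC[C@H](O)[C@@H]3CO)C[C@@H](OC(=O)/C(C)=C\C)[C@@H]12 | intermediate
25 | CNP0346171.1 | C=C1C(=O)O[C@@H]2[C@@H]3O[C@](C)(CC[C@H](OC(C)=O)[C@@H]3COC(C)=O)C[C@@H](OC(=O)/C(C)=C\C)[C@@H]12 | target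

**Totals.** 15 steps; longest linear sequence 15 steps, from (R)-linalool.

**Steps most likely to fail**

Step 12. The strain of the trans-bridged closure may slow the intramolecular allylation so much that protonation of the allylindium or intermolecular addition takes over; the acid stage could also be diverted by rearrangement of the epoxide or dehydration of the β-hydroxy aldehyde. The fallback reverses the order of ring formation, ten-membered carbocycle first and ether bridge second, and sets out from 12. Morita–Baylis–Hillman reaction of the enal with 14 (DABCO) would give the dienyl carbinol F1. TEMPO/PhI(OAc)2 would give its C8 aldehyde F2, and NBS/Me2S the (2Z,4E)-2-(bromomethyl)dienoate aldehyde F3. CrCl2 in THF at high dilution (Nozaki–Hiyama–Kishi-type allylation through the γ-carbon C7) would close the ten-membered carbocycle F4. Buffered mCPBA should epoxidise the ring (E)-C5=C6 bond from the periphery, leaving the electron-poor acrylate, to give the epoxide F5. CSA would then trigger the transannular opening at C5 by the C10 hydroxyl, and the route is rejoined at 19.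

Step 13. The two secondary hydroxyls may not be discriminated well enough, or the C8 hydroxyl may lactonise onto the ester before it is acylated. The fallback separates the two hydroxyls in time and sets out from 17. Only the acid stage of step 12 is run and the hydroxy oxepane 18 is isolated. TESCl/imidazole would give the C6 triethylsilyl ether F6, and the indium Barbier closure the bicyclic C6-silyl ether C8-alcohol F7, in which C8–OH is the only free hydroxyl. Esterification as in step 13 would give the angelate F8. CSA in CH2Cl2 with MeOH (2 equiv) would remove the triethylsilyl group and lactonise, rejoining the route at 23.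

Step 9. The amine-catalysed addition may be slow enough for DABCO to open or epimerise the epoxy aldehyde. The fallback replaces the catalytic reaction by a preformed acrylate α-anion equivalent and sets out from 13. [1-(Methoxycarbonyl)vinyl]diisobutylalane F9, made from methyl propiolate and iBu2AlH with N-methylmorpholine N-oxide in THF at 0 °C (vinylalumination), would add to the aldehyde at low temperature and give 15 directly.

**Further compounds**

F1 | step 12 | dienyl Morita–Baylis–Hillman carbinol from 12 | OCC[C@](C)(O)CC[C@@H]1O[Si](C(C)(C)C)(C(C)(C)C)OC[C@@H]1/C=C/C(O)C(=C)C(=O)OC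
F2 | step 12 | C8 aldehyde of F1 | O=CC[C@](C)(O)CC[C@@H]1O[Si](C(C)(C)C)(C(C)(C)C)OC[C@@H]1/C=C/C(O)C(=C)C(=O)OC
F3 | step 12 | (2Z,4E)-2-(bromomethyl)dienoate aldehyde | O=CC[C@](C)(O)CC[C@@H]1O[Si](C(C)(C)C)(C(C)(C)C)OC[C@@H]1/C=C/C=C(\CBr)C(=O)OC
F4 | step 12 | ten-membered carbocycle (C7–C8 closed, (E)-C5=C6, C8–OH, C10–OH) | C=C(C(=O)OC)[C@H]1/C=C/[C@H]2CO[Si](C(C)(C)C)(C(C)(C)C)O[C@H]2CC[C@@](C)(O)C[C@H]1O
F5 | step 12 | (5S,6S)-epoxide of F4 | C=C(C(=O)OC)[C@H]1[C@@H]2O[C@H]2[C@H]3CO[Si](C(C)(C)C)(C(C)(C)C)O[C@H]3CC[C@@](C)(O)C[C@H]1O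
F6 | step 13 | C6 triethylsilyl ether of 18 | O=CC[C@@]1(C)CC[C@@H]2O[Si](C(C)(C)C)(C(C)(C)C)OC[C@@H]2[C@@H](O1)[C@@H](O[Si](CC)(CC)CC)/C=C(\CBr)C(=O)OC
F7 | step 13 | bicyclic C6-silyl ether C8-alcohol | C=C(C(=O)OC)[C@H]1[C@H](O[Si](CC)(CC)CC)[C@@H]2O[C@](C)(CC[C@@H]3O[Si](C(C)(C)C)(C(C)(C)C)OC[C@@H]32)C[C@H]1O
F8 | step 13 | C8 angelate of F7 | C=C(C(=O)OC)[C@H]1[C@H](O[Si](CC)(CC)CC)[C@@H]2O[C@](C)(CC[C@@H]3O[Si](C(C)(C)C)(C(C)(C)C)OC[C@@H]32)C[C@H]1OC(=O)/C(C)=C\C
F9 | step 9 | [1-(methoxycarbonyl)vinyl]diisobutylalane | C=C(C(=O)OC)[Al](CC(C)C)CC(C)C
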